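The earlier runs and the new flask come from a simulation with made-up constants; noise was put on by code.

I decide to count in fractions of the substrate charge and to follow one number: the partner charged per substrate, minus the two that bis adduct takes. In dawn it is 0.500, and I call it the spare partner.

| setting | Thursday's | Sunday's | dawn | dusk |
|---|---|---|---|---|
| substrate | 0.80 M | 0.80 M | 0.80 M | 0.80 M |
| coupling partner | 0.52 M | 0.98 M | 2.00 M | 0.400 M |
| remark | run made earlier | run made earlier |  |  |
| time |  |  | 2.0 d | 2.0 d |

- Thursday's (time / h: bis adduct / %, tris adduct / %): 10.0: 9.8, 0; 20.0: 14.8, 0; 30.0: 16.9, 0; 40.0: 17.3, 0.1; 50.0: 17.2, 0.6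
- Sunday's (time / h: bis adduct / %, tris adduct / %): 10.0: 26.3, 0; 20.0: 37.2, 0.6; 30.0: 42.4, 0.3; 40.0: 44.5, 1.0; 50.0: 45.0, 0.5

(standard deviation of a reading: 0.3 percentage points)

* which of these holds the largest part of the substrate at the end of dawn (first product / substrate / bis adduct / tris adduct / tetra adduct)
* which of these holds the largest part of the substrate at the end of dusk (first product / substrate / bis adduct / tris adduct / tetra adduct)
* amount of bis adduct at the end of dawn, in percent of the substrate charged

- a reading or a percentage of tris adduct counts all its forms, free or not

Thursday's run is short by 1.35 and Sunday's by 0.775. Both flatten, with bis adduct reading 17.2% and 45.0% at 50.0 h, which fits flasks short of partner. Dusk is short by 1.50, so partner is the limiting reagent there, and at least half stays substrate.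

Dawn has a positive spare, so my first estimate is bis adduct at the full charge. But the spare can go on reacting. If substrate and first product finish, the loss of bis adduct is at most the spare, which leaves 50.0%. That bound ignores speed, so I compute the correction.

Sunday's last two tris readings average 0.750%, which is 1.67% of its bis adduct. I scale by the partner charge, 2.04 times Sunday's, and by the time, 1.60 times the 30.0 h in which Sunday's curve nearly flattened. The loss comes to 5.44%. But those readings are 1.0% and 0.5%, with a scatter of 0.3 percentage points. The higher one alone gives 7.34%, so I commit to 92.7% of bis adduct, with the low side open.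

The forecast names bis adduct for dawn and substrate for dusk. It puts bis adduct at 87%, lower than my figure, and it expects in dawn that “substrate and first product are gone within about 15 h, leaving about 0.4 M partner”.

Dawn ends with bis adduct ahead at 84.3%. Dusk ends with substrate ahead at 61.9%.

    substrate + coupling partner → first product (k = 0.230 M⁻¹ h⁻¹)
    coupling partner + first product → bis adduct (k = 0.340 M⁻¹ h⁻¹)
    coupling partner + bis adduct → tris adduct (k = 0.0110 M⁻¹ h⁻¹)
    coupling partner + tris adduct → tetra adduct (k = 0.100 M⁻¹ h⁻¹)
    coupling partner ⇌ dormant form (K = 0.600, k = 0.390 h⁻¹)
    crystals ⇌ tris adduct, rate k6*(cs6 - [tris adduct]) while solid is left; crystals form when [tris adduct] > cs6 (solubility = 0.120 M, k = 8.90 h⁻¹)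

In dawn the first two additions run early: at 1.00 d they have 96% and 90% of their turnover up to 2.00 d behind them, and substrate stands at 5.07%. The addition to bis adduct runs later, with half its turnover up to that time done at 0.883 d. In dawn at 2.00 d, per substrate, 0.169 has gone beyond bis adduct, free partner holds 0.238 and dormant form 0.146, while substrate and first product still owe 0.0536 against the spare of 0.500. The neighbour with 0.50 M of partner is short by 1.38, and at 2.00 d it holds 54.7% substrate, 16.5% bis adduct and 0.311% of its partner charge.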